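**Structural features**

The target is the B-type proanthocyanidin dimer gallocatechin-(4α→8)-epicatechin. It consists of two flavan-3-ol units: the upper unit has benzo ring A fused to pyran ring C and carries the pyrogallol ring B at C2; the lower unit has benzo ring D fused to pyran ring F and carries the catechol ring E. Lower-unit atoms are marked with their ring letter, e.g. C8(D), C2(F). The units are joined by one single bond from C4 of ring C to C8(D). Ring C holds three contiguous stereocentres, C2 (R), C3 (S) and C4 (S), all-trans: ring B at C2 and ring D at C4 lie on one face, the C3 hydroxyl and the C4 hydrogen on the other. Ring F holds the 2,3-cis pair C2(F) (R) and C3(F) (R) of epicatechin, remote from ring C. Fragile groups are the nine free phenols (ring B oxidises readily), the C4–C8(D) bond, which lies between two phloroglucinol-type rings and ionises in acid, and the benzylic C2–O1 bonds, which open in base once the para phenols are free. The real difficulty is the C4–C8(D) bond: it must form at C8(D) and not C6(D), between two hindered electron-rich rings, without chain growth, and with C4 trans to C3. The key step exploits the fact that the C3–O and C4–H bonds of ring C are syn to each other and anti to ring B: this is exactly what a syn addition of H and OH across a C3=C4 double bond, steered by C2, delivers.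

**Logic of the disconnections**

15 to 14: the ten O–CH2Ph bonds are cut. Benzyl ethers mask the nine phenols and the ring F hydroxyl, so every earlier intermediate is stable to air, base, organometallics and borane, and one neutral hydrogenolysis ends the route. The demand is that hydrogenolysis spares the benzylic C2–O1 bonds and the C4–C8(D) bond.

14 to 12 (key): the C3–O and C4–H bonds of ring C are cut, leaving a C3=C4 double bond. These two bonds are syn and both anti to ring B, so they can be added in one stereospecific event. Two of the three stereocentres of ring C disappear, and C4 becomes sp2, so the inter-unit bond carries no stereochemistry in 12. The forward step must put boron on C3, on the face opposite ring B, and must leave C2 untouched. In one sentence, the route is the hydroboration–oxidation of the alkene 12, in which both flavan units are already joined.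

12 to 5 and 9 (through 10 and 11): the C4–C8(D) bond is cut as an sp2–sp2 bond. The site is fixed on both sides, by the triflate at C4 and the bromine at C8(D), so no C6(D) isomer can form; neither partner nor the product can react a second time, so no oligomer can form. Two fragments of equal size result. The forward step is a congested cross-coupling and must run below the temperature at which the 2H-chromene could lose its C2 configuration.

5 to 4, 3, 2 and 1: the O–Tf bond is cut back to the C4 ketone, and the C3 oxygen is restored to reach 1. Compound 1 is an inexpensive natural product that already has rings A and B fully oxygenated, the C4 carbonyl, and C2 in the configuration needed. Its C3 hydroxyl is given up on purpose, because C3 must be sp2 in 12; it returns in step 9 together with the C4 hydrogen. No asymmetric step is needed. The demand is that C2, which is β to the carbonyl, survives deoxygenation and triflation; both are therefore run without a free enolate at ambient temperature.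

9 to 8, 7 and 6: the O–benzyl bond at C3(F), the C8(D)–Br bond and four phenolic O–benzyl bonds are cut. Compound 6 supplies both stereocentres of ring F, and the bromine marks C8(D) as the coupling site. The demand is bromination at C8(D) rather than C6(D) or ring E.

**Other disconnections considered**

Alternative 1: the cut is C4–C8(D), between a C4 cation and the unsubstituted C8(D) position (the first plan to come to mind). The forward key step is a TMSOTf-promoted Friedel–Crafts coupling of the 4-methoxy flavan-3-ol A1 (two steps from 2) with an excess of 7, giving the nonabenzyl dimer A2, then hydrogenolysis. The chosen plan is preferred for three structural reasons. A2 is still a phloroglucinol-type nucleophile, so chain growth can only be suppressed by excess 7. The cation can also be taken up at C6(D). The C4 configuration rests on a facial preference of a planar cation rather than on a mechanism. The chosen plan removes all three at the cost of a few steps.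

Alternative 2: the cut is the same bond with reversed polarity, C4 as an enolate carbon and C8(D) as the aryl halide. The forward key step is a palladium-catalysed α-arylation at C4 of the flavan-3-one A4 with 9, giving ketone A5, followed by hydride reduction at C3 to 14. A4 would come from (−)-epigallocatechin A3 by phenol benzylation and Dess–Martin oxidation. This plan is two steps shorter. However, C2–H of A4 and A5 is α to the ketone, benzylic and α to oxygen, so the only purchased stereocentre of ring C is exposed to the base the arylation needs. The reduction must also deliver hydride to C3 from the face that carries ring B and ring D; a ketone flanked by two α-aryl groups is expected to be attacked from the other face and to give the all-cis alcohol. The chosen plan never places C2 α to a carbonyl and sets C3 and C4 by a syn addition.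

Alternative 3: the cut is C4–C4a, so that ring C is closed last. The forward key step is ionisation of the C4 carbinol of the acyclic aryl ether A6 (stabilised by ring D), followed by intramolecular Friedel–Crafts attack of the symmetric 3,5-bis(benzyloxy)phenyl ether, giving the undecabenzyl dimer A7. The appeal is that ring A enters as a symmetric unit. Against it, A6 needs C2 and C3 from an asymmetric epoxidation, an aryl ether formation with clean inversion at a benzylic carbon that ionises easily, protecting-group changes and an aryllithium addition, which makes the longest line clearly longer. C4 would depend on a conformational preference in a cationic closure, and the acid that triggers it also threatens the new acid-labile bond.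

Key step: step 9

Assumption: commercial 1 and 6 are taken as the enantiopure natural (2R,3R) compounds and are the only sources of chirality. C2 of 4, 5 and 12 is named S only because the CIP priorities change when C3 loses its oxygen; the atoms do not move.

**Route**

Step 1
Reactants: 1 (+)-dihydromyricetin, (2R,3R)-3,5,7-trihydroxy-2-(3,4,5-trihydroxyphenyl)chroman-4-one
Product: 2 (2R,3R)-5,7-bis(benzyloxy)-3-hydroxy-2-[3,4,5-tris(benzyloxy)phenyl]chroman-4-one
Conditions: BnBr (6 equiv), K2CO3 (6 equiv), DMF, Ar, 0 °C → rt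
Reagents that add atoms: benzyl bromide, BrCc1ccccc1
Why: Williamson etherification of the five phenols; carbonate does not alkylate the aliphatic C3 hydroxyl, and once the para phenol of ring B is benzylated ring C can no longer open through a quinone methide, so C2 and C3 should be kept.

Step 2
Reactants: 2 (2R,3R)-5,7-bis(benzyloxy)-3-hydroxy-2-[3,4,5-tris(benzyloxy)phenyl]chroman-4-one
Product: 3 (2R,3R)-5,7-bis(benzyloxy)-4-oxo-2-[3,4,5-tris(benzyloxy)phenyl]chroman-3-yl acetate
Conditions: Ac2O, pyridine, DMAP (cat.), CH2Cl2, 0 °C → rt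
Reagents that add atoms: acetic anhydride, CC(=O)OC(C)=O
Why: DMAP-catalysed O-acylation of the secondary C3 alcohol turns it into the leaving group for the reductive cleavage; no stereocentre is touched.

Step 3
Reactants: 3 (2R,3R)-5,7-bis(benzyloxy)-4-oxo-2-[3,4,5-tris(benzyloxy)phenyl]chroman-3-yl acetate
Product: 4 (2S)-5,7-bis(benzyloxy)-2-[3,4,5-tris(benzyloxy)phenyl]chroman-4-one
Conditions: SmI2 (2.5 equiv), THF/MeOH, −78 °C
Reagents that add atoms: none
Why: SmI2 reductive cleavage of an α-acyloxy ketone: electron transfer to the aryl ketone gives a ketyl that expels acetate, and the resulting samarium enolate is protonated at C3 by methanol at −78 °C before it can open ring C; C2 is not involved and keeps its spatial arrangement.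

Step 4
Reactants: 4 (2S)-5,7-bis(benzyloxy)-2-[3,4,5-tris(benzyloxy)phenyl]chroman-4-one
Product: 5 (2S)-5,7-bis(benzyloxy)-2-[3,4,5-tris(benzyloxy)phenyl]-2H-chromen-4-yl trifluoromethanesulfonate
Conditions: Tf2O (1.3 equiv), 2,6-di-tert-butyl-4-methylpyridine (1.5 equiv), CH2Cl2, −20 °C → rt
Reagents that add atoms: trifluoromethanesulfonic anhydride, O=S(=O)(OS(=O)(=O)C(F)(F)F)C(F)(F)F
Why: enol triflate formation by O-sulfonylation of the electron-rich C4 carbonyl and loss of H3 to the hindered pyridine; only C3 carries α-hydrogens, and because no enolate is formed the retro-oxa-Michael opening that would racemise C2 is avoided.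

Step 5
Reactants: 6 (−)-epicatechin, (2R,3R)-2-(3,4-dihydroxyphenyl)chroman-3,5,7-triol
Product: 7 (2R,3R)-5,7-bis(benzyloxy)-2-[3,4-bis(benzyloxy)phenyl]chroman-3-ol
Conditions: BnBr (4.4 equiv), K2CO3 (5 equiv), DMF, Ar, 0 °C → rt
Reagents that add atoms: benzyl bromide, BrCc1ccccc1
Why: Williamson etherification of the four phenols under conditions that leave the secondary alcohol and both stereocentres of ring F alone.

Step 6
Reactants: 7 (2R,3R)-5,7-bis(benzyloxy)-2-[3,4-bis(benzyloxy)phenyl]chroman-3-ol
Product: 8 (2R,3R)-5,7-bis(benzyloxy)-2-[3,4-bis(benzyloxy)phenyl]-8-bromochroman-3-ol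
Conditions: NBS (1.0 equiv), CH2Cl2, −78 °C → 0 °C
Reagents that add atoms: N-bromosuccinimide, O=C1CCC(=O)N1Br
Why: electrophilic aromatic bromination of the phloroglucinol-type ring D; C8(D), between the ring oxygen and one benzyloxy group, is less hindered than C6(D), between two benzyloxy groups, and ring E is far less activated.

Step 7
Reactants: 8 (2R,3R)-5,7-bis(benzyloxy)-2-[3,4-bis(benzyloxy)phenyl]-8-bromochroman-3-ol
Product: 9 (2R,3R)-3,5,7-tris(benzyloxy)-2-[3,4-bis(benzyloxy)phenyl]-8-bromochroman
Conditions: NaH (1.5 equiv), BnBr (1.5 equiv), Bu4NI (cat.), DMF, 0 °C → rt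
Reagents that add atoms: benzyl bromide, BrCc1ccccc1
Why: Williamson etherification of the C3(F) alkoxide removes the only acidic proton before the lithiation; the aryl bromide is inert to NaH.

Step 8
Reactants: 9 (2R,3R)-3,5,7-tris(benzyloxy)-2-[3,4-bis(benzyloxy)phenyl]-8-bromochroman; 5 (2S)-5,7-bis(benzyloxy)-2-[3,4,5-tris(benzyloxy)phenyl]-2H-chromen-4-yl trifluoromethanesulfonate
Product: 12 (2R,3R)-3,5,7-tris(benzyloxy)-2-[3,4-bis(benzyloxy)phenyl]-8-{(2S)-5,7-bis(benzyloxy)-2-[3,4,5-tris(benzyloxy)phenyl]-2H-chromen-4-yl}chroman, via aryllithium 10 (not isolated), via arylzinc chloride 11 (not isolated)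
Conditions: 9 (1.4 equiv), n-BuLi, THF, −78 °C; ZnCl2, −78 °C → rt; then 5 (1.0 equiv), Pd2(dba)3 (2.5 mol%), SPhos (10 mol%), THF, 55 °C
Reagents that add atoms: none
Why: Negishi cross-coupling: bromine–lithium exchange is faster than any deprotonation at −78 °C, the zinc reagent is mild enough for the triflate, and the bulky biaryl phosphine drives the congested reductive elimination. No stereocentre is formed; the site on ring D is fixed by the bromine of 9 and the site on ring C by the triflate of 5.

Step 9
Reactants: 12 (2R,3R)-3,5,7-tris(benzyloxy)-2-[3,4-bis(benzyloxy)phenyl]-8-{(2S)-5,7-bis(benzyloxy)-2-[3,4,5-tris(benzyloxy)phenyl]-2H-chromen-4-yl}chroman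
Product: 14 (2R,3S,4S)-5,7-bis(benzyloxy)-4-{(2R,3R)-3,5,7-tris(benzyloxy)-2-[3,4-bis(benzyloxy)phenyl]chroman-8-yl}-2-[3,4,5-tris(benzyloxy)phenyl]chroman-3-ol, via C3 alkylborane 13 (not isolated)
Conditions: BH3·THF (5 equiv), THF, 0 °C → rt; then 3 M NaOH, 30% H2O2, 0 °C → rt
Reagents that add atoms: hydrogen peroxide, OO
Why: Hydroboration–oxidation of a trisubstituted styrene-type alkene, the reaction type that converts flav-3-enes into 2,3-trans-flavan-3-ols. BH3 adds across C3=C4 through a four-centre transition state: boron goes to C3, the less substituted carbon, because the developing positive charge is best carried by C4, which is benzylic to ring A and ring D, and the hydride goes to C4 on the same face. No ring is closed. C3: the borane should approach on the face opposite ring B at the neighbouring C2, so boron, and after oxidation with retention the hydroxyl, ends up trans to ring B (3S). C4: the hydrogen is delivered syn to boron, which places ring D trans to the C3 oxygen and cis to ring B (4S); this relation is fixed by the mechanism. The selectivity needed is facial, and it rests on C2, the only stereocentre next to the carbon that receives boron; ring D stands perpendicular to the alkene and screens both faces about equally, and the stereocentres of ring F are remote. Oxidation by hydroperoxide (boron-to-oxygen 1,2-shift) replaces boron by oxygen and leaves the benzyl ethers alone.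

Step 10
Reactants: 14 (2R,3S,4S)-5,7-bis(benzyloxy)-4-{(2R,3R)-3,5,7-tris(benzyloxy)-2-[3,4-bis(benzyloxy)phenyl]chroman-8-yl}-2-[3,4,5-tris(benzyloxy)phenyl]chroman-3-ol
Product: 15 gallocatechin-(4α→8)-epicatechin, (2R,3S,4S)-4-[(2R,3R)-2-(3,4-dihydroxyphenyl)-3,5,7-trihydroxychroman-8-yl]-2-(3,4,5-trihydroxyphenyl)chroman-3,5,7-triol
Conditions: H2 (1 atm), Pd(OH)2/C, THF/MeOH/H2O, rt; filtration under Ar, lyophilisation
Reagents that add atoms: none
Why: hydrogenolysis of the ten benzyl ethers under neutral conditions; the ring C–O bonds and the C4–C8(D) bond are much slower to cleave than O-benzyl bonds, and no stereocentre is involved.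

**Compound list**

1 | (+)-dihydromyricetin, (2R,3R)-3,5,7-trihydroxy-2-(3,4,5-trihydroxyphenyl)chroman-4-one | Oc1cc(O)c2c(c1)O[C@H](c1cc(O)c(O)c(O)c1)[C@@H](O)C2=O | starting material
2 | (2R,3R)-5,7-bis(benzyloxy)-3-hydroxy-2-[3,4,5-tris(benzyloxy)phenyl]chroman-4-one | c1ccccc1COc1cc(OCc3ccccc3)c2c(c1)O[C@H](c1cc(OCc3ccccc3)c(OCc3ccccc3)c(OCc3ccccc3)c1)[C@@H](O)C2=O | intermediate
3 | (2R,3R)-5,7-bis(benzyloxy)-4-oxo-2-[3,4,5-tris(benzyloxy)phenyl]chroman-3-yl acetate | c1ccccc1COc1cc(OCc3ccccc3)c2c(c1)O[C@H](c1cc(OCc3ccccc3)c(OCc3ccccc3)c(OCc3ccccc3)c1)[C@@H](OC(C)=O)C2=O | intermediate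
4 | (2S)-5,7-bis(benzyloxy)-2-[3,4,5-tris(benzyloxy)phenyl]chroman-4-one | c1ccccc1COc1cc(OCc3ccccc3)c2c(c1)O[C@H](c1cc(OCc3ccccc3)c(OCc3ccccc3)c(OCc3ccccc3)c1)CC2=O | intermediate
5 | (2S)-5,7-bis(benzyloxy)-2-[3,4,5-tris(benzyloxy)phenyl]-2H-chromen-4-yl trifluoromethanesulfonate | c1ccccc1COc1cc(OCc3ccccc3)c2c(c1)O[C@H](c1cc(OCc3ccccc3)c(OCc3ccccc3)c(OCc3ccccc3)c1)C=C2OS(=O)(=O)C(F)(F)F | intermediate
6 | (−)-epicatechin, (2R,3R)-2-(3,4-dihydroxyphenyl)chroman-3,5,7-triol | Oc1cc(O)c2c(c1)O[C@H](c1ccc(O)c(O)c1)[C@H](O)C2 | starting material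
7 | (2R,3R)-5,7-bis(benzyloxy)-2-[3,4-bis(benzyloxy)phenyl]chroman-3-ol | c1ccccc1COc1cc(OCc3ccccc3)c2c(c1)O[C@H](c1ccc(OCc3ccccc3)c(OCc3ccccc3)c1)[C@H](O)C2 | intermediate
8 | (2R,3R)-5,7-bis(benzyloxy)-2-[3,4-bis(benzyloxy)phenyl]-8-bromochroman-3-ol | c1ccccc1COc1cc(OCc3ccccc3)c2c(c1Br)O[C@H](c1ccc(OCc3ccccc3)c(OCc3ccccc3)c1)[C@H](O)C2 | intermediate
9 | (2R,3R)-3,5,7-tris(benzyloxy)-2-[3,4-bis(benzyloxy)phenyl]-8-bromochroman | c1ccccc1COc1cc(OCc3ccccc3)c2c(c1Br)O[C@H](c1ccc(OCc3ccccc3)c(OCc3ccccc3)c1)[C@H](OCc1ccccc1)C2 | intermediate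
10 | aryllithium: 9 with lithium in place of bromine at C8 | c1ccccc1COc1cc(OCc3ccccc3)c2c(c1[Li])O[C@H](c1ccc(OCc3ccccc3)c(OCc3ccccc3)c1)[C@H](OCc1ccccc1)C2 | intermediate (not isolated)
11 | arylzinc chloride: 9 with ZnCl in place of bromine at C8 | c1ccccc1COc1cc(OCc3ccccc3)c2c(c1[Zn]Cl)O[C@H](c1ccc(OCc3ccccc3)c(OCc3ccccc3)c1)[C@H](OCc1ccccc1)C2 | intermediate (not isolated)
12 | (2R,3R)-3,5,7-tris(benzyloxy)-2-[3,4-bis(benzyloxy)phenyl]-8-{(2S)-5,7-bis(benzyloxy)-2-[3,4,5-tris(benzyloxy)phenyl]-2H-chromen-4-yl}chroman | c1ccccc1COc1cc(OCc3ccccc3)c2c(c1)O[C@H](c1cc(OCc3ccccc3)c(OCc3ccccc3)c(OCc3ccccc3)c1)C=C2c1c(OCc3ccccc3)cc(OCc3ccccc3)c2c1O[C@H](c1ccc(OCc3ccccc3)c(OCc3ccccc3)c1)[C@H](OCc1ccccc1)C2 | intermediate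
13 | C3 monoalkylborane: 14 with BH2 in place of the C3 hydroxyl (boron trans to ring B, cis to the new C4 hydrogen) | c1ccccc1COc1cc(OCc3ccccc3)c2c(c1)O[C@H](c1cc(OCc3ccccc3)c(OCc3ccccc3)c(OCc3ccccc3)c1)[C@@H](B)[C@@H]2c1c(OCc3ccccc3)cc(OCc3ccccc3)c2c1O[C@H](c1ccc(OCc3ccccc3)c(OCc3ccccc3)c1)[C@H](OCc1ccccc1)C2 | intermediate (not isolated)
14 | (2R,3S,4S)-5,7-bis(benzyloxy)-4-{(2R,3R)-3,5,7-tris(benzyloxy)-2-[3,4-bis(benzyloxy)phenyl]chroman-8-yl}-2-[3,4,5-tris(benzyloxy)phenyl]chroman-3-ol | c1ccccc1COc1cc(OCc3ccccc3)c2c(c1)O[C@H](c1cc(OCc3ccccc3)c(OCc3ccccc3)c(OCc3ccccc3)c1)[C@@H](O)[C@@H]2c1c(OCc3ccccc3)cc(OCc3ccccc3)c2c1O[C@H](c1ccc(OCc3ccccc3)c(OCc3ccccc3)c1)[C@H](OCc1ccccc1)C2 | intermediate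
15 | gallocatechin-(4α→8)-epicatechin (CNP0225927.3) | Oc1cc(O)c2c(c1)O[C@H](c1cc(O)c(O)c(O)c1)[C@@H](O)[C@@H]2c1c(O)cc(O)c2c1O[C@H](c1ccc(O)c(O)c1)[C@H](O)C2 | target

**Step count and risk**

Total: 10 steps. Longest linear sequence: 7 steps (1 → 2 → 3 → 4 → 5 → 12 → 14 → 15, steps 1–4 and 8–10); the branch from 6 has 6 steps.

Least certain steps:

Step 9 (key). Three things may go wrong: poor facial selectivity if ring B does not screen C3 well enough; slow addition at the crowded alkene; and base-induced elimination of the β-aryloxy borane, which would open ring C during oxidation. A buffered oxidant is the first tactical remedy. The fallback abandons the alkene and uses the cationic coupling; it sets out from 2 and 7 and comes back at 14. Compound 2 is reduced with NaBH4 (THF/EtOH, 0 °C) to (2R,3S,4R)-5,7-bis(benzyloxy)-2-[3,4,5-tris(benzyloxy)phenyl]chroman-3,4-diol F1. Compound 7 is benzylated at O3 (NaH, BnBr, DMF) to (2R,3R)-3,5,7-tris(benzyloxy)-2-[3,4-bis(benzyloxy)phenyl]chroman F2. F1 is then ionised at C4 with TMSOTf (CH2Cl2, −78 °C) in the presence of excess F2; attack of C8(D) anti to the C3 oxygen should give 14.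

Step 8. Transmetalation and reductive elimination may stall between the two ortho-flanked carbons, the arylzinc may be protonated instead, and prolonged heating may erode C2 of the 2H-chromene by reversible opening of the C2–O1 bond. The fallback replaces cross-coupling by carbonyl addition; it sets out from 10 and 4 and comes back at 12. Compound 10 is transmetalated with anhydrous CeCl3 (THF, −78 °C) to the arylcerium dichloride F3. F3 adds to the C4 carbonyl of 4 to give the tertiary carbinol (2S)-5,7-bis(benzyloxy)-4-hydroxy-4-{(2R,3R)-3,5,7-tris(benzyloxy)-2-[3,4-bis(benzyloxy)phenyl]chroman-8-yl}-2-[3,4,5-tris(benzyloxy)phenyl]chroman F4 (either C4 epimer serves). Dehydration with the Burgess reagent (benzene, 50 °C) can only go toward C3 and should give 12.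

Step 4. The O-triflated cation may open at C2–O1 before it loses H3, which would scramble C2, and the electron-rich enol triflate may hydrolyse on handling. The fallback avoids the triflate and the organozinc altogether; it sets out from 4 and 9 and comes back at 12. Compound 4 is condensed with TsNHNH2 (MeOH, cat. AcOH, 60 °C) to the N-tosylhydrazone F5. F5 is coupled with 9 (Pd2(dba)3, XPhos, LiOt-Bu, dioxane, 90 °C) in a Barluenga coupling: the diazo compound formed in the flask gives a palladium carbene, ring D migrates to C4, and β-hydride elimination toward C3 should give 12.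

Step 3. The samarium enolate may open ring C by β-elimination of the ring A phenoxide before it is protonated, which would cost the C2 configuration, and the ketone may be reduced further. The fallback uses a radical instead of an enolate; it sets out from 2 and comes back at 4. Compound 2 is converted with PhOC(S)Cl, pyridine and DMAP (CH2Cl2) into the O-phenyl thionocarbonate F6. F6 is deoxygenated with Bu3SnH and AIBN (toluene, 80 °C; Barton–McCombie); the C3 radical is α to the ketone and should take hydrogen from the stannane to give 4.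

**Further compounds**

F1 | step 9 | (2R,3S,4R)-5,7-bis(benzyloxy)-2-[3,4,5-tris(benzyloxy)phenyl]chroman-3,4-diol | c1ccccc1COc1cc(OCc3ccccc3)c2c(c1)O[C@H](c1cc(OCc3ccccc3)c(OCc3ccccc3)c(OCc3ccccc3)c1)[C@@H](O)[C@@H]2O
F2 | step 9 | (2R,3R)-3,5,7-tris(benzyloxy)-2-[3,4-bis(benzyloxy)phenyl]chroman | c1ccccc1COc1cc(OCc3ccccc3)c2c(c1)O[C@H](c1ccc(OCc3ccccc3)c(OCc3ccccc3)c1)[C@H](OCc1ccccc1)C2
F3 | step 8 | arylcerium dichloride: 9 with CeCl2 in place of bromine at C8 | c1ccccc1COc1cc(OCc3ccccc3)c2c(c1[Ce](Cl)Cl)O[C@H](c1ccc(OCc3ccccc3)c(OCc3ccccc3)c1)[C@H](OCc1ccccc1)C2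
F4 | step 8 | (2S)-5,7-bis(benzyloxy)-4-hydroxy-4-{(2R,3R)-3,5,7-tris(benzyloxy)-2-[3,4-bis(benzyloxy)phenyl]chroman-8-yl}-2-[3,4,5-tris(benzyloxy)phenyl]chroman, C4 epimers | c1ccccc1COc1cc(OCc3ccccc3)c2c(c1)O[C@H](c1cc(OCc3ccccc3)c(OCc3ccccc3)c(OCc3ccccc3)c1)CC2(O)c1c(OCc3ccccc3)cc(OCc3ccccc3)c2c1O[C@H](c1ccc(OCc3ccccc3)c(OCc3ccccc3)c1)[C@H](OCc1ccccc1)C2
F5 | step 4 | N-tosylhydrazone of 4 at C4 | c1ccccc1COc1cc(OCc3ccccc3)c2c(c1)O[C@H](c1cc(OCc3ccccc3)c(OCc3ccccc3)c(OCc3ccccc3)c1)CC2=NNS(=O)(=O)c1ccc(C)cc1
F6 | step 3 | O-[(2R,3R)-5,7-bis(benzyloxy)-4-oxo-2-[3,4,5-tris(benzyloxy)phenyl]chroman-3-yl] O-phenyl carbonothioate | c1ccccc1COc1cc(OCc3ccccc3)c2c(c1)O[C@H](c1cc(OCc3ccccc3)c(OCc3ccccc3)c(OCc3ccccc3)c1)[C@@H](OC(=S)Oc1ccccc1)C2=O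
A1 | alternative 1 | (2R,3S,4R)-5,7-bis(benzyloxy)-4-methoxy-2-[3,4,5-tris(benzyloxy)phenyl]chroman-3-ol | c1ccccc1COc1cc(OCc3ccccc3)c2c(c1)O[C@H](c1cc(OCc3ccccc3)c(OCc3ccccc3)c(OCc3ccccc3)c1)[C@@H](O)[C@@H]2OC
A2 | alternative 1 | (2R,3S,4S)-5,7-bis(benzyloxy)-4-{(2R,3R)-5,7-bis(benzyloxy)-2-[3,4-bis(benzyloxy)phenyl]-3-hydroxychroman-8-yl}-2-[3,4,5-tris(benzyloxy)phenyl]chroman-3-ol | c1ccccc1COc1cc(OCc3ccccc3)c2c(c1)O[C@H](c1cc(OCc3ccccc3)c(OCc3ccccc3)c(OCc3ccccc3)c1)[C@@H](O)[C@@H]2c1c(OCc3ccccc3)cc(OCc3ccccc3)c2c1O[C@H](c1ccc(OCc3ccccc3)c(OCc3ccccc3)c1)[C@H](O)C2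
A3 | alternative 2 | (−)-epigallocatechin, (2R,3R)-2-(3,4,5-trihydroxyphenyl)chroman-3,5,7-triol | Oc1cc(O)c2c(c1)O[C@H](c1cc(O)c(O)c(O)c1)[C@H](O)C2
A4 | alternative 2 | (2R)-5,7-bis(benzyloxy)-2-[3,4,5-tris(benzyloxy)phenyl]chroman-3-one | c1ccccc1COc1cc(OCc3ccccc3)c2c(c1)O[C@H](c1cc(OCc3ccccc3)c(OCc3ccccc3)c(OCc3ccccc3)c1)C(=O)C2
A5 | alternative 2 | (2R,4S)-5,7-bis(benzyloxy)-4-{(2R,3R)-3,5,7-tris(benzyloxy)-2-[3,4-bis(benzyloxy)phenyl]chroman-8-yl}-2-[3,4,5-tris(benzyloxy)phenyl]chroman-3-one | c1ccccc1COc1cc(OCc3ccccc3)c2c(c1)O[C@H](c1cc(OCc3ccccc3)c(OCc3ccccc3)c(OCc3ccccc3)c1)C(=O)[C@@H]2c1c(OCc3ccccc3)cc(OCc3ccccc3)c2c1O[C@H](c1ccc(OCc3ccccc3)c(OCc3ccccc3)c1)[C@H](OCc1ccccc1)C2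
A6 | alternative 3 | acyclic carbinol: 1-{(2R,3R)-3,5,7-tris(benzyloxy)-2-[3,4-bis(benzyloxy)phenyl]chroman-8-yl}-2-(benzyloxy)-3-[3,5-bis(benzyloxy)phenoxy]-3-[3,4,5-tris(benzyloxy)phenyl]propan-1-ol, (2S,3R) in the chain, C1 epimers | c1ccccc1COc1cc(OCc3ccccc3)cc(c1)O[C@H](c1cc(OCc3ccccc3)c(OCc3ccccc3)c(OCc3ccccc3)c1)[C@@H](OCc1ccccc1)C(O)c1c(OCc3ccccc3)cc(OCc3ccccc3)c2c1O[C@H](c1ccc(OCc3ccccc3)c(OCc3ccccc3)c1)[C@H](OCc1ccccc1)C2
A7 | alternative 3 | (2R,3S,4S)-3,5,7-tris(benzyloxy)-4-{(2R,3R)-3,5,7-tris(benzyloxy)-2-[3,4-bis(benzyloxy)phenyl]chroman-8-yl}-2-[3,4,5-tris(benzyloxy)phenyl]chroman | c1ccccc1COc1cc(OCc3ccccc3)c2c(c1)O[C@H](c1cc(OCc3ccccc3)c(OCc3ccccc3)c(OCc3ccccc3)c1)[C@@H](OCc1ccccc1)[C@@H]2c1c(OCc3ccccc3)cc(OCc3ccccc3)c2c1O[C@H](c1ccc(OCc3ccccc3)c(OCc3ccccc3)c1)[C@H](OCc1ccccc1)C2
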